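**Assumption:** natural trans-phytol, (2E,7R,11R), ≥97% E, is purchased. Its two methyl-bearing stereocentres become C4′ and C8′ of the target unchanged (chiral pool). If only E/Z material is available, it is purified on AgNO3–silica first.

The target SMILES corresponds to natural (2R,4′R,8′R)-δ-tocopherol.

## Retrosynthetic overview

1. δ-Tocopherol (9) ⇐ O-demethylation of its 6-O-methyl ether 8.
2. Chroman ring (the only ring formed; the arene is purchased) and the C2 stereocentre ⇐ catalyst-controlled asymmetric cycloisomerisation (O1–C2 bond) of ortho-phytylphenol 7. This is the new step.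
3. 7 ⇐ aryl–allyl C–C coupling (C4a–C4 bond) of the aryl cuprate from bromide 3 with phytyl bromide 5, then MOM removal.
4. 4′R and 8′R ⇐ natural phytol 4; arene ⇐ 4-methoxy-2-methylphenol 1.

## Route

**Step 1**
Reactants: 1, 4-methoxy-2-methylphenol
Product: 2, 2-bromo-4-methoxy-6-methylphenol
Conditions: NBS (1.0 equiv), i-Pr2NH (10 mol%), CH2Cl2, 0 °C
Reagents that add atoms: N-bromosuccinimide, O=C1CCC(=O)N1Br
Why: Amine-mediated ortho-selective electrophilic aromatic bromination of a phenol; OH is the dominant director, its para position is blocked by OMe and one ortho position by CH3, so Br enters the single free ortho carbon.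

**Step 2**
Reactants: 2, 2-bromo-4-methoxy-6-methylphenol
Product: 3, 1-bromo-5-methoxy-2-(methoxymethoxy)-3-methylbenzene
Conditions: NaH, MOMCl, THF/DMF, 0 °C → rt
Reagents that add atoms: chloromethyl methyl ether (MOMCl), COCCl
Why: Williamson-type O-alkylation of the sodium phenoxide (MOM acetal protection) masks the acidic OH for the organolithium step, and the MOM oxygen stabilises the ortho-aryllithium by chelation.

**Step 3**
Reactants: 4, (2E,7R,11R)-3,7,11,15-tetramethylhexadec-2-en-1-ol (natural phytol)
Product: 5, (2E,7R,11R)-1-bromo-3,7,11,15-tetramethylhexadec-2-ene (phytyl bromide)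
Conditions: PBr3 (0.4 equiv), pyridine (cat.), Et2O, −10 → 0 °C; used crude
Reagents that add atoms: phosphorus tribromide, BrP(Br)Br
Why: SN2 bromination of a primary allylic alcohol via its bromophosphite at low temperature keeps the E olefin and does not touch the remote 7R and 11R centres.

**Step 4**
Reactants: 3, 1-bromo-5-methoxy-2-(methoxymethoxy)-3-methylbenzene; 5, phytyl bromide
Product: 6, 5-methoxy-2-(methoxymethoxy)-1-methyl-3-[(2E,7R,11R)-3,7,11,15-tetramethylhexadec-2-en-1-yl]benzene
Conditions: 3 (1.2 equiv), n-BuLi, THF, −78 °C; CuBr·SMe2 (0.6 equiv), −78 → −40 °C; then 5, −78 → 0 °C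
Reagents that add atoms: none
Why: Br–Li exchange, transmetalation to the diaryl cuprate and α-selective (SN2) allylic substitution on the primary allylic bromide is the standard aryl-cuprate prenylation; E geometry is retained and no stereocentre is formed.

**Step 5**
Reactants: 6, MOM-protected ortho-phytyl arene
Product: 7, 4-methoxy-2-methyl-6-[(2E,7R,11R)-3,7,11,15-tetramethylhexadec-2-en-1-yl]phenol
Conditions: AcCl (0.5 equiv) in MeOH (HCl generated in situ), 0 °C → rt; NaHCO3 work-up
Reagents that add atoms: none
Why: Acid-catalysed acetal methanolysis of the aryl MOM ether; dilute HCl levelled by MeOH at rt does not protonate the trisubstituted olefin (prenylated phenols routinely survive this), so no racemic ring closure occurs.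

**Step 6 (key step, new)**
Reactants: 7, 4-methoxy-2-methyl-6-[(2E,7R,11R)-phytyl]phenol
Product: 8, (2R)-6-methoxy-2,8-dimethyl-2-[(4R,8R)-4,8,12-trimethyltridecyl]chromane (δ-tocopherol methyl ether)
Conditions: confined chiral imidodiphosphorimidate (IDPi) Brønsted acid (BINOL-derived, bulky 3,3′-aryl groups, N-triflyl core; 5 mol%), cyclohexane (0.1 M), 5 Å MS, 50 °C, Ar. The catalyst enantiomer that gives 2R is identified on the first run by chiral HPLC of 8 against the 2-epimer.
Reagents that add atoms: none (cycloisomerisation)
Why: Proposed new method: a strongly acidic, confined chiral Brønsted acid acts as a small-molecule "tocopherol cyclase"; its acidic N–H protonates the E-trisubstituted olefin at the CH carbon (Markovnikov) while the phenol O–H, hydrogen-bonded to a basic oxygen of the same chiral anion, attacks the developing tertiary cation at C3 of the phytyl chain in a concerted-asynchronous six-membered ring closure. Because the E geometry fixes where CH3 and the C16 chain sit, the two olefin faces are stereo-differentiating, and delivery of oxygen to the Re face of C3 (priorities =CH > CH2 chain > CH3) gives 2R under catalyst control, with the remote 7R and 11R centres as spectators. The closest known reaction types are IDPi-catalysed asymmetric intramolecular hydroalkoxylation of unactivated 1,1-disubstituted alkenols to tetrahydrofurans and the racemic acid-catalysed chroman closure used industrially for tocopherols. To my knowledge it has not been shown for a phenol nucleophile adding to an internal trisubstituted allyl-arene olefin to form a 2,2-dialkylchroman.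

**Step 7**
Reactants: 8, (2R,4′R,8′R)-δ-tocopherol methyl ether
Product: 9, (2R)-2,8-dimethyl-2-[(4R,8R)-4,8,12-trimethyltridecyl]chroman-6-ol (δ-tocopherol, target)
Conditions: EtSNa (5 equiv), DMF, 130 °C, Ar; then aq. NH4Cl
Reagents that add atoms: none (CH3 removed; H from work-up)
Why: SN2 O-demethylation of an unhindered aryl methyl ether by thiolate; the tertiary-alkyl aryl ether of the chroman cannot undergo SN2 and no acid is present, so C2 cannot ionise and 2R is preserved.

## Compound list

1 | 4-methoxy-2-methylphenol | COc1ccc(O)c(C)c1 | starting material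
2 | 2-bromo-4-methoxy-6-methylphenol | COc1cc(C)c(O)c(Br)c1 | intermediate
3 | 1-bromo-5-methoxy-2-(methoxymethoxy)-3-methylbenzene | COCOc1c(C)cc(OC)cc1Br | intermediate
4 | (2E,7R,11R)-3,7,11,15-tetramethylhexadec-2-en-1-ol (natural phytol) | OC/C=C(\C)CCC[C@H](C)CCC[C@H](C)CCCC(C)C | starting material
5 | (2E,7R,11R)-1-bromo-3,7,11,15-tetramethylhexadec-2-ene (phytyl bromide) | BrC/C=C(\C)CCC[C@H](C)CCC[C@H](C)CCCC(C)C | intermediate
6 | 5-methoxy-2-(methoxymethoxy)-1-methyl-3-[(2E,7R,11R)-3,7,11,15-tetramethylhexadec-2-en-1-yl]benzene | COCOc1c(C)cc(OC)cc1C/C=C(\C)CCC[C@H](C)CCC[C@H](C)CCCC(C)C | intermediate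
7 | 4-methoxy-2-methyl-6-[(2E,7R,11R)-3,7,11,15-tetramethylhexadec-2-en-1-yl]phenol | COc1cc(C)c(O)c(C/C=C(\C)CCC[C@H](C)CCC[C@H](C)CCCC(C)C)c1 | intermediate
8 | (2R)-6-methoxy-2,8-dimethyl-2-[(4R,8R)-4,8,12-trimethyltridecyl]chromane | Cc1cc(OC)cc2c1O[C@](C)(CCC[C@H](C)CCC[C@H](C)CCCC(C)C)CC2 | intermediate
9 | (2R)-2,8-dimethyl-2-[(4R,8R)-4,8,12-trimethyltridecyl]chroman-6-ol (δ-tocopherol) | Cc1cc(O)cc2c1O[C@](C)(CCC[C@H](C)CCC[C@H](C)CCCC(C)C)CC2 | target

## Summary

Total steps: 7.
Longest linear sequence: 6 (steps 1, 2, 4, 5, 6, 7 from compound 1; step 3 is a one-step branch).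

Three steps most likely to fail:

1. **Step 6 (proposed new asymmetric cycloisomerisation).** Risks are low reactivity of the internal trisubstituted olefin in the confined pocket, insufficient Me versus CH2R face discrimination, and olefin isomerisation that leaks the 2S epimer. Fallback (known chemistry): Shi asymmetric epoxidation of the E-trisubstituted olefin of MOM ether 6, then acid-mediated (CSA) MOM loss and 6-endo epoxide opening by the phenol oxygen at the tertiary carbon with inversion to give the 3-hydroxychroman, then Barton–McCombie deoxygenation of the 3-OH to reach 8. The Shi ketone enantiomer is chosen to place the epoxide oxygen on the Si face of C3, so the invertive opening gives 2R.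

2. **Step 4 (aryl cuprate allylation).** Risks are competing SN2′ attack giving the branched tertiary isomer, E/Z erosion, and homocoupling of the bromide. Fallback: switch to a Pd-catalysed π-allyl Stille coupling of the aryl stannane (from 3: n-BuLi, then Bu3SnCl) with 5 (Pd2(dba)3, AsPh3), which couples at the less hindered allyl terminus to give the linear E product.

3. **Step 7 (thiolate demethylation).** Risks are the forcing temperature and air oxidation of the electron-rich phenoxide. Fallback: change the protecting-group strategy by carrying the C6 oxygen as a benzyl ether from the outset (starting from 4-(benzyloxy)-2-methylphenol through the same sequence) and finishing with neutral hydrogenolysis (H2, Pd/C). This is possible because no olefin remains after step 6.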